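# Proposed synthesis of the guaiane veratrate 26 (CNP0304846.1) by a late McMurry closure of the methylcyclopentene

## The problem

Target 26 is a trans-fused hydroazulene, numbered as a guaiane: five-membered ring C1–C5, seven-membered ring C1, C5–C10, methyls on C4 and C10, isopropyl on C7. It has seven stereocentres (C1, C3, C4, C5, C7, C8, C10), a C3–C4 epoxide, a tertiary C10 alcohol and a 3,4-dimethoxybenzoate at C8. On the seven-membered ring the C7 isopropyl, the C8 oxygen, the C10 hydroxyl and the C1–C2 bond lie on one face; the C5–C4 bond and the C10 methyl lie on the other, so the ring fusion is trans and the C8/C10 oxygens are syn.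

Only C7 needs absolute control. The rest can be relayed: C7 directs C5 across the ring, C5 directs C1 by trans alkylation, C1 directs the C10 carbinol, the C10 hydroxyl directs C8, and the trans fusion directs the epoxide.

The C8 oxygen is cis to the neighbouring isopropyl group. No reagent that adds oxygen or boron to a C8=C9 π bond will place it there, so C8 has to be set by hydride addition to a C8 ketone.

The trisubstituted epoxide is acid-labile, the aryl ester will not survive hydrides, organometallics or low-valent metals, and the tertiary alcohol can dehydrate; epoxide and ester must therefore come last.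

The feature that makes the key step possible is the C3–C4 epoxide with its C4 methyl: it is the oxide of a trisubstituted C3=C4 alkene. That alkene is the deoxygenative union of a C3 aldehyde (formylmethyl arm on C1) with a C4 methyl ketone (acetyl on C5). On a preformed cycloheptane these trans arms are gauche neighbours, and joining them creates no stereocentre.

## Retrosynthesis

**Epoxide (26 ⇒ 25).** The two C–O bonds of the epoxide are cut first. The epoxide is the most fragile group, and its precursor, the C3=C4 alkene of ester 25, is inert to everything before it. The forward step needs a peracid to attack the face syn to H-1.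

**Ester (25 ⇒ 23 + 24).** The acyl C–O bond is cut to diol 23 and 3,4-dimethoxybenzoyl chloride 24. Putting the ester on earlier would expose it to the reductive coupling. The forward step only has to distinguish a secondary from a tertiary hydroxyl.

**Diol protection (23 ⇒ 22).** The syn 1,3-diol is carried as acetonide 22. One group covers both hydroxyls, stops the C10 hydroxyl from forming a lactol with the C3 aldehyde, and forms only if C8 and C10 are syn. It also holds the ring in the chair in which the C1 and C5 substituents are equatorial.

**Key cut (22 ⇒ 20).** The C3=C4 double bond is cut to keto aldehyde 20. Against cuts inside the seven-membered ring, this one removes a ring without removing a stereocentre and leaves a monocyclic cycloheptane whose centres can be set one after another. The forward reaction must couple two electrophilic carbons intramolecularly without epimerising C5.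

**Carbonyls from alkenes (20 ⇒ 18).** Both carbonyls are traced to terminal alkenes: the formylmethyl arm to an allyl group and the acetyl group to an isopropenyl group. Diene 18 is inert to bases, hydrides and organometallics, carries no epimerisable ketone, and releases both carbonyls in one oxidative cleavage just before they are needed.

**C8 configuration (18 ⇒ 17 ⇒ 15 ⇒ 14).** Acetonide 18 comes from syn diol 17. The C8–H bond of 17 is cut to β-hydroxy ketone 15, where chelation to the C10 hydroxyl and the adjacent isopropyl group both send hydride to the same face. Ketone 15 comes from the C8-epimeric diol 14 by oxidation. This detour costs two steps and is accepted because no direct oxygenation can give the cis C7/C8 relation.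

**C10 carbinol (14 ⇒ 13).** The C10–methyl bond is cut to β-hydroxy ketone 13. The forward addition of a methyl nucleophile must come anti to the C1 allyl group.

**C8 oxygen (13 ⇒ 11).** The C8–O bond is cut to enone 11. A conjugate borylation–oxidation is asked only for regiochemistry; the configuration it gives at C8 is erased later.

**Enone (11 ⇒ 9).** The C8=C9 double bond is removed to give ketone 9. The forward step is a dehydrogenation through the kinetic enolate on the methylene side.

**Two side chains (9 ⇒ 5 + 6 + 7).** The C5–isopropenyl and C1–allyl bonds are cut together to enone 5, isopropenylmagnesium bromide 6 and allyl bromide 7. This is preferred over separate introductions because the enolate from the conjugate addition fixes the alkylation site at C1 and the trans C1/C5 relation. The forward step must add trans to the remote isopropyl group.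

**Ring size and chirality (5 ⇒ 3 ⇒ 2 ⇒ 1).** Enone 5 is cut between C10 and C5, removing C1, to silyloxycyclopropane 3 and then silyl enol ether 2. Enol ether 2 is the desymmetrised form of achiral 4-isopropylcyclohexanone 1. The enol ether that carries the chirality is also the substrate of the ring expansion, so no step is spent on functional-group change between the two.

## Roads not taken

**Alternative 1: carbene cyclopropanation–Cope (4+3) annulation.**
- Cut: C7–C8 and C1–C10, leaving a cyclopentane that already holds C2–C4.
- Forward step: a (CO)5Cr=C(OMe)(alkenyl) centre at C8 cyclopropanates the acyclic C6=C7 bond; the cis-dialkenylcyclopropane unit then rearranges across C1–C10 to cycloheptadiene A1.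
- Merits: convergent; the seven-membered ring, two C–C bonds and the C7 and C10 centres arise in one operation; C8 appears as an enol ether, one hydrolysis away from the ketone that the present plan also uses to set C8.
- Weak points here: the quaternary C10 centre depends on the geometry of an oxygenated trisubstituted alkene and on a boat transition state. The trans ring fusion must still be made by face-selective reduction of C5=C6. The saturated C3-silyloxy/C4-methyl pattern of A1 needs a regioselective dehydration before the epoxide can be made. Chromium is stoichiometric.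
- Comparison: this road is better in convergence and in bonds formed per step. The chosen plan sets against it a ring fusion fixed as trans before the second ring exists, and an alkene that is already the direct epoxide precursor.

**Alternative 2: allenic Pauson–Khand reaction.**
- Cut: C1–C5, C2–C3 and C3–C4, so both rings come from an acyclic allene–yne.
- Forward step: [Rh(CO)2Cl]2 under CO joins the distal allene double bond, the alkyne and CO to dienone A2.
- Merits: catalytic; all ring carbons and the C4 methyl in one step; only C7 and C8 have to be prepared beforehand. It is the shortest way to the hydroazulene skeleton and is better than the chosen plan in step economy up to the bicycle.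
- Weak points here: A2 is flat at C1, C4, C5 and C10 and carries a C3 ketone. The trans fusion, the C10 tertiary alcohol and the C3–C4 epoxide (four to five stereocentres) must all be drawn from a cross-conjugated dienone whose only resident centres, C7 and C8, are remote. The C3 carbonyl has to be turned into the C3=C4 alkene.
- Comparison: the chosen plan gives up the one-step ring construction. In return C1, C5 and C10 are placed while a cycloheptanone carbonyl and its enolate can direct them.

**Alternative 3: gold-catalysed alkyne–alkene–ketone cascade.**
- Cut: C1–C5, C10–O and C6–C7.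
- Forward step: [(2-biphenyl)tBu2P]Au(NCMe)SbF6 activates the C5≡C6 alkyne; C1 of the alkene attacks C5, the C7 ketone oxygen traps C10, and the alkenyl-gold carbon C6 closes onto the C7 oxocarbenium ion to give the oxa-bridged A3.
- Merits: three bonds, both carbocycles and the C1, C7 and C10 centres in one mild catalytic step. It has the highest bond economy of all four roads.
- Weak points here: the target has no 7,10-ether. The tertiary allylic C7–O bond would have to be cleaved reductively with hydrogen delivered to C7 so that isopropyl ends cis to the C8 oxygen. C5=C6 must then be hydrogenated to the trans fusion, and the C3/C4 pattern needs the same dehydration as in alternative 1.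
- Comparison: the cascade suits oxygen-bridged guaianes and here builds a bridge that must be taken apart at the most hindered carbon. The chosen plan is longer, but each centre except C8 is introduced in its final form, and C8 is corrected by one oxidation–reduction pair.

Key step: step 12

Assumption: lithium (R,R)-bis(1-phenylethyl)amide is taken to give (S)-4-alkyl-1-silyloxycyclohexenes, so the (S,S)-amide is specified for 2; if the sense is the reverse, the antipodal amide is used and nothing else changes.

## Route

Step 1
Reactants: 1 4-isopropylcyclohexanone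
Product: 2 (R)-4-isopropyl-1-(trimethylsilyloxy)cyclohex-1-ene
Conditions: (S,S)-bis(1-phenylethyl)amine, nBuLi, LiCl, TMSCl (in situ quench), THF, −78 °C
Reagents that add atoms: chlorotrimethylsilane, C[Si](C)(C)Cl
Why: Enantioselective deprotonation of a prochiral 4-substituted cyclohexanone by a C2-symmetric chiral lithium amide, with the enolate silylated as it forms; the base chooses between the two enantiotopic axial α-hydrogens and so sets C7.

Step 2
Reactants: 2 (R)-4-isopropyl-1-(trimethylsilyloxy)cyclohex-1-ene
Product: 3 (4R)-4-isopropyl-1-(trimethylsilyloxy)bicyclo[4.1.0]heptane (mixture at the cyclopropane carbons)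
Conditions: Et2Zn, CH2I2, toluene, 0 °C to rt
Reagents that add atoms: diiodomethane, ICI
Why: Simmons–Smith cyclopropanation (Furukawa variant) of an electron-rich silyl enol ether; the two new centres are destroyed in step 3, so its facial selectivity does not matter.

Step 3
Reactants: 3 (4R)-4-isopropyl-1-(trimethylsilyloxy)bicyclo[4.1.0]heptane
Product: 5 (R)-5-isopropylcyclohept-2-en-1-one, via β-chloro ketone 4 (not isolated)
Conditions: FeCl3, DMF, 0 °C to rt; then NaOAc, MeOH, reflux
Reagents that add atoms: none
Why: Ito–Saegusa ring expansion: one-electron oxidation of the silyloxycyclopropane cleaves the internal bond to a ring-enlarged β-keto radical that takes up chlorine, and NaOAc eliminates HCl to the conjugated enone; the carbon from step 2 becomes C1 and C7 is untouched.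

Step 4
Reactants: 5 (R)-5-isopropylcyclohept-2-en-1-one; 6 isopropenylmagnesium bromide; 7 allyl bromide
Product: 9 (2R,3S,5R)-2-allyl-5-isopropyl-3-(prop-1-en-2-yl)cycloheptan-1-one, via bromomagnesium enolate 8 (not isolated)
Conditions: CuBr·SMe2 (20 mol%), THF, −78 to −40 °C; then 7, DMPU, −40 °C to rt
Reagents that add atoms: none
Why: Copper-catalysed conjugate addition followed by enolate alkylation. The organocopper should add axially to the chair-like enone that keeps the isopropyl group equatorial, placing isopropenyl at C5 trans to isopropyl at C7. Enolate 8 should then be allylated at C1 on the face away from the new neighbour, giving the trans C1/C5 pair.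

Step 5
Reactants: 9 (2R,3S,5R)-2-allyl-5-isopropyl-3-(prop-1-en-2-yl)cycloheptan-1-one
Product: 11 (4R,6S,7R)-7-allyl-4-isopropyl-6-(prop-1-en-2-yl)cyclohept-2-en-1-one, via lithium enolate 10 (not isolated)
Conditions: LiN(iPr)2, THF, −78 °C; then N-tert-butylbenzenesulfinimidoyl chloride, −78 °C
Reagents that add atoms: none
Why: Kinetic deprotonation takes the C9 methylene proton rather than the hindered tertiary C1–H, and Mukaiyama dehydrogenation of enolate 10 gives the C8=C9 enone in one flask; no palladium is brought near the two terminal alkenes.

Step 6
Reactants: 11 (4R,6S,7R)-7-allyl-4-isopropyl-6-(prop-1-en-2-yl)cyclohept-2-en-1-one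
Product: 13 (2R,3S,5R,6S)-2-allyl-6-hydroxy-5-isopropyl-3-(prop-1-en-2-yl)cycloheptan-1-one, via β-boryl ketone 12 (not isolated)
Conditions: B2pin2, CuCl (5 mol%), DPEphos, NaOtBu (cat.), MeOH, THF, rt; then NaBO3·4H2O, THF/H2O, rt
Reagents that add atoms: sodium perborate (NaBO3·4H2O), [Na+].[O-]OB=O
Why: Copper-catalysed conjugate borylation of the enone only (isolated alkenes do not react), anti to the C7 isopropyl, then perborate oxidation with retention; only the position of the oxygen matters, since C8 is reset in steps 8 and 9.

Step 7
Reactants: 13 (2R,3S,5R,6S)-2-allyl-6-hydroxy-5-isopropyl-3-(prop-1-en-2-yl)cycloheptan-1-one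
Product: 14 (1S,3S,4R,6S,7R)-7-allyl-4-isopropyl-1-methyl-6-(prop-1-en-2-yl)cycloheptane-1,3-diol
Conditions: MeMgBr (excess), CeCl3, THF, −78 °C
Reagents that add atoms: methylmagnesium bromide, C[Mg]Br
Why: CeCl3-promoted Grignard 1,2-addition, which suppresses enolisation and retro-aldol cleavage; the methyl group should enter anti to the adjacent equatorial allyl group (equatorial attack), so the C10 hydroxyl ends cis to the C1 side chain.

Step 8
Reactants: 14 (1S,3S,4R,6S,7R)-7-allyl-4-isopropyl-1-methyl-6-(prop-1-en-2-yl)cycloheptane-1,3-diol
Product: 15 (2R,4S,5R,6S)-5-allyl-6-hydroxy-2-isopropyl-6-methyl-4-(prop-1-en-2-yl)cycloheptan-1-one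
Conditions: Dess–Martin periodinane, NaHCO3, CH2Cl2, 0 °C to rt
Reagents that add atoms: none
Why: Dess–Martin oxidation touches only the secondary alcohol; the buffered neutral medium should prevent retro-aldol cleavage, dehydration and epimerisation of C7, now α to the ketone.

Step 9
Reactants: 15 (2R,4S,5R,6S)-5-allyl-6-hydroxy-2-isopropyl-6-methyl-4-(prop-1-en-2-yl)cycloheptan-1-one
Product: 17 (1S,3R,4R,6S,7R)-7-allyl-4-isopropyl-1-methyl-6-(prop-1-en-2-yl)cycloheptane-1,3-diol, via diethylboron chelate 16 (not isolated)
Conditions: Et2BOMe, THF/MeOH (4:1), −78 °C; then NaBH4; methanolic work-up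
Reagents that add atoms: none
Why: Narasaka–Prasad reduction: boron ties the C10 oxygen to the C8 carbonyl in chelate 16, and external hydride attacks the face opposite the chelate, which is also the face anti to the C7 isopropyl. Both effects should give the C8 hydroxyl syn to the C10 hydroxyl and cis to isopropyl.

Step 10
Reactants: 17 (1S,3R,4R,6S,7R)-7-allyl-4-isopropyl-1-methyl-6-(prop-1-en-2-yl)cycloheptane-1,3-diol
Product: 18 acetonide of 17 (isopropylidene bridge between the C8 and C10 oxygens)
Conditions: 2-methoxypropene, PPTS (cat.), CH2Cl2, 0 °C
Reagents that add atoms: 2-methoxypropene, COC(C)=C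
Why: Kinetic acetalisation of a syn 1,3-diol; only the syn isomer can bridge, so the step also confirms the outcome of steps 7 and 9, and the tertiary hydroxyl is masked before the aldehyde appears.

Step 11
Reactants: 18 acetonide of 17
Product: 20 keto aldehyde acetonide (C1 formylmethyl, C5 acetyl, trans), via bis-ozonide 19 (not isolated)
Conditions: O3, CH2Cl2, −78 °C; then PPh3, −78 °C to rt
Reagents that add atoms: ozone, [O-][O+]=O
Why: Ozonolysis (Criegee mechanism) of both terminal alkenes with reductive work-up turns allyl into the C3 aldehyde arm and isopropenyl into the C4 methyl ketone; the acetal and saturated skeleton are inert, and 20 is used at once to avoid aldol reaction or C5 epimerisation.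

Step 12
Reactants: 20 keto aldehyde acetonide
Product: 22 (1R,5S,7R,8R,10S)-guai-3-ene-8,10-diol acetonide, via titanium pinacolate 21 (not isolated)
Conditions: TiCl3(DME)1.5, Zn–Cu couple, DME, reflux; 20 added by syringe pump (high dilution)
Reagents that add atoms: none
Why: Low-valent titanium (formally zerovalent, from TiCl3(DME)1.5 and Zn–Cu couple) transfers one electron to each carbonyl; the titanium-bound ketyl carbons C3 and C4 join to pinacolate 21, and deoxygenation on the metal at reflux releases the C3=C4 alkene. The closest known reaction type is the intramolecular McMurry coupling of keto aldehydes to cycloalkenes. The five-membered ring C1–C5 closes by C3–C4 bond formation, formally a 5-exo addition of the aldehyde ketyl to the ketone carbonyl. No stereocentre is created: the two carbinol centres of 21 become sp2, and C1 and C5 are spectators. The step needs intramolecular rather than intermolecular coupling, which slow addition at high dilution should secure. The aldehyde/ketone cross-coupling follows from both groups being in one molecule. The acetonide holds the cycloheptane in the chair in which the trans C1 and C5 arms are both equatorial and gauche, so the carbonyl carbons are close and the stable C5 configuration is kept. The acetal and the rest of the skeleton are not reducible under these conditions.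

Step 13
Reactants: 22 (1R,5S,7R,8R,10S)-guai-3-ene-8,10-diol acetonide
Product: 23 (1R,5S,7R,8R,10S)-guai-3-ene-8,10-diol
Conditions: AcOH/THF/H2O, 40 °C
Reagents that add atoms: none
Why: Acid-catalysed hydrolysis of a strained bridged acetonide proceeds under mild acid that the trisubstituted alkene and tertiary alcohol should tolerate.

Step 14
Reactants: 23 (1R,5S,7R,8R,10S)-guai-3-ene-8,10-diol; 24 3,4-dimethoxybenzoyl chloride
Product: 25 (1R,5S,7R,8R,10S)-10-hydroxyguai-3-en-8-yl 3,4-dimethoxybenzoate
Conditions: DMAP, Et3N, CH2Cl2, rt
Reagents that add atoms: none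
Why: DMAP-catalysed acylation reaches the secondary C8 hydroxyl and leaves the tertiary C10 hydroxyl alone, so no protecting group is needed.

Step 15
Reactants: 25 (1R,5S,7R,8R,10S)-10-hydroxyguai-3-en-8-yl 3,4-dimethoxybenzoate
Product: 26 (1R,3R,4S,5S,7R,8R,10S)-3,4-epoxy-10-hydroxyguaian-8-yl 3,4-dimethoxybenzoate
Conditions: mCPBA, NaHCO3, CH2Cl2, 0 °C
Reagents that add atoms: 3-chloroperbenzoic acid, OOC(=O)c1cccc(Cl)c1
Why: Prilezhaev epoxidation of the only alkene. In the trans-fused envelope the pseudoaxial allylic hydrogens at C5 and C2 point to the face that also carries isopropyl, ester and the C10 oxygen, so the peracid should approach the opposite face, syn to H-1, and set C3 and C4; the buffer protects the epoxide.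

## Compound list

1 | 4-isopropylcyclohexanone | CC(C)C1CCC(=O)CC1 | starting material
2 | (R)-4-isopropyl-1-(trimethylsilyloxy)cyclohex-1-ene | C[Si](C)(C)OC1=CC[C@H](C(C)C)CC1 | intermediate
3 | (4R)-4-isopropyl-1-(trimethylsilyloxy)bicyclo[4.1.0]heptane, mixture at the cyclopropane carbons | C[Si](C)(C)OC12CC1C[C@H](C(C)C)CC2 | intermediate
4 | (5R)-3-chloro-5-isopropylcycloheptan-1-one, mixture at the chlorinated carbon (not isolated) | O=C1CC(Cl)C[C@H](C(C)C)CC1 | intermediate
5 | (R)-5-isopropylcyclohept-2-en-1-one | O=C1C=CC[C@H](C(C)C)CC1 | intermediate
6 | isopropenylmagnesium bromide | CC(=C)[Mg]Br | starting material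
7 | allyl bromide | C=CCBr | starting material
8 | bromomagnesium enolate of the conjugate adduct, isopropenyl trans to isopropyl (not isolated) | Br[Mg]OC1=C[C@@H](C(C)=C)C[C@H](C(C)C)CC1 | intermediate
9 | (2R,3S,5R)-2-allyl-5-isopropyl-3-(prop-1-en-2-yl)cycloheptan-1-one (allyl trans to isopropenyl, isopropenyl trans to isopropyl) | O=C1CC[C@@H](C(C)C)C[C@H](C(C)=C)[C@H]1CC=C | intermediate
10 | lithium enolate of 9 towards the C9 methylene (not isolated) | [Li]OC1=CC[C@@H](C(C)C)C[C@H](C(C)=C)[C@H]1CC=C | intermediate
11 | (4R,6S,7R)-7-allyl-4-isopropyl-6-(prop-1-en-2-yl)cyclohept-2-en-1-one | O=C1C=C[C@@H](C(C)C)C[C@H](C(C)=C)[C@H]1CC=C | intermediate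
12 | β-boryl ketone, pinacolboryl group at C8 trans to isopropyl (not isolated) | O=C1C[C@H](B2OC(C)(C)C(C)(C)O2)[C@@H](C(C)C)C[C@H](C(C)=C)[C@H]1CC=C | intermediate
13 | (2R,3S,5R,6S)-2-allyl-6-hydroxy-5-isopropyl-3-(prop-1-en-2-yl)cycloheptan-1-one (hydroxyl trans to isopropyl) | O=C1C[C@H](O)[C@@H](C(C)C)C[C@H](C(C)=C)[C@H]1CC=C | intermediate
14 | (1S,3S,4R,6S,7R)-7-allyl-4-isopropyl-1-methyl-6-(prop-1-en-2-yl)cycloheptane-1,3-diol (anti 1,3-diol) | O[C@H]1C[C@](C)(O)[C@H](CC=C)[C@@H](C(C)=C)C[C@@H]1C(C)C | intermediate
15 | (2R,4S,5R,6S)-5-allyl-6-hydroxy-2-isopropyl-6-methyl-4-(prop-1-en-2-yl)cycloheptan-1-one | O=C1C[C@](C)(O)[C@H](CC=C)[C@@H](C(C)=C)C[C@@H]1C(C)C | intermediate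
16 | diethylboron chelate of 15, O-BEt2 on the C10 oxygen bound to the C8 carbonyl (not isolated) | O=C1C[C@](C)(OB(CC)CC)[C@H](CC=C)[C@@H](C(C)=C)C[C@@H]1C(C)C | intermediate
17 | (1S,3R,4R,6S,7R)-7-allyl-4-isopropyl-1-methyl-6-(prop-1-en-2-yl)cycloheptane-1,3-diol (syn 1,3-diol, secondary hydroxyl cis to isopropyl) | O[C@@H]1C[C@](C)(O)[C@H](CC=C)[C@@H](C(C)=C)C[C@@H]1C(C)C | intermediate
18 | acetonide of 17 (isopropylidene bridge between the C8 and C10 oxygens) | CC1(C)O[C@@H]2C[C@](C)(O1)[C@H](CC=C)[C@@H](C(C)=C)C[C@@H]2C(C)C | intermediate
19 | bis-ozonide of 18, a 1,2,4-trioxolane on each former alkene, mixture at the trioxolane carbons (not isolated) | CC1(C)O[C@@H]2C[C@](C)(O1)[C@H](CC3OCOO3)[C@@H](C3(C)OCOO3)C[C@@H]2C(C)C | intermediate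
20 | keto aldehyde acetonide: cycloheptane acetonide with C1 formylmethyl and C5 acetyl, trans | CC1(C)O[C@@H]2C[C@](C)(O1)[C@H](CC=O)[C@@H](C(C)=O)C[C@@H]2C(C)C | intermediate
21 | titanium pinacolate: cis-3,4-diolate of the closed guaiane acetonide on titanium, drawn schematically, C3/C4 face undefined (not isolated) | CC1(C)O[C@@H]2C[C@](C)(O1)[C@@H]3CC4O[Ti]OC4(C)[C@H]3C[C@@H]2C(C)C | intermediate
22 | (1R,5S,7R,8R,10S)-guai-3-ene-8,10-diol acetonide | CC1(C)O[C@@H]2C[C@](C)(O1)[C@@H]3CC=C(C)[C@H]3C[C@@H]2C(C)C | intermediate
23 | (1R,5S,7R,8R,10S)-guai-3-ene-8,10-diol | O[C@@H]1C[C@](C)(O)[C@@H]2CC=C(C)[C@H]2C[C@@H]1C(C)C | intermediate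
24 | 3,4-dimethoxybenzoyl chloride | COc1ccc(C(Cl)=O)cc1OC | starting material
25 | (1R,5S,7R,8R,10S)-10-hydroxyguai-3-en-8-yl 3,4-dimethoxybenzoate | COc1ccc(C(=O)O[C@@H]2C[C@](C)(O)[C@@H]3CC=C(C)[C@H]3C[C@@H]2C(C)C)cc1OC | intermediate
26 | (1R,3R,4S,5S,7R,8R,10S)-3,4-epoxy-10-hydroxyguaian-8-yl 3,4-dimethoxybenzoate (CNP0304846.1) | COc1ccc(C(=O)O[C@@H]2C[C@](C)(O)[C@@H]3C[C@H]4O[C@@]4(C)[C@H]3C[C@@H]2C(C)C)cc1OC | target

## Step count and least certain steps

Total step count: 15. Longest linear sequence: 15 steps (1 to 26); 6, 7 and 24 are purchased.

**Step 12 (key step).** The 1,5-keto aldehyde may undergo aldol condensation on the Lewis-acidic titanium chlorides before electron transfer, C5 may epimerise next to the ketone, or the coupling may stop at the pinacol stage. All three come from the long residence time that slow addition imposes. Fallback: ring-closing metathesis of diene 18, whose allyl and isopropenyl groups are the same C3 and C4 carbons, using second-generation Grubbs catalyst (H2IMes)(PCy3)Cl2Ru=CHPh in CH2Cl2 at 40 °C. It leaves the route at 18, bypasses 20, and returns at 22 without a new compound.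

**Step 4.** Facial control by the remote C7 isopropyl group may be incomplete, because chair and twist forms of a cycloheptenone lie close in energy; some C5/C7-cis material would then form. Fallback: place a second equatorial substituent next to the isopropyl group before the addition.
- From 1, the antipodal lithium (R,R)-bis(1-phenylethyl)amide with TMSCl gives (S)-4-isopropyl-1-(trimethylsilyloxy)cyclohex-1-ene F1.
- Pd(OAc)2 in MeCN (Saegusa–Ito oxidation) converts F1 into (R)-4-isopropylcyclohex-2-en-1-one F2.
- Conjugate borylation–oxidation as in step 6 gives (3S,4R)-3-hydroxy-4-isopropylcyclohexan-1-one F3, and TBSCl/imidazole gives its silyl ether F4.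
- LiN(iPr)2/TMSCl deprotonates away from the silyloxy carbon to enol ether F5.
- Et2Zn/CH2I2 gives cyclopropane F6, and FeCl3 then NaOAc gives (5R,6S)-6-(tert-butyldimethylsilyloxy)-5-isopropylcyclohept-2-en-1-one F7.
- In F7 both substituents are equatorial, and addition trans to the 5-substituent and cis to the 6-substituent are the preferences of cycloheptenones. Reaction with 6 and 7 as in step 4 gives the allylated ketone F8.
- Bu4NF removes the silyl group and the route is rejoined at 13.

**Step 7.** The methyl group may add partly from the wrong face of the flexible cycloheptanone, or the magnesium β-alkoxide may fragment by retro-aldol reaction. Fallback: from 13, dimethylsulfonium methylide (Corey–Chaykovsky reaction), whose small ylide prefers the trajectory opposite to that of a Grignard reagent, gives the spiro-epoxide F9. LiAlH4 opens F9 at the methylene carbon and the route is rejoined at 14.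

**Step 15.** Hydrogen bonding of the peracid to the free C10 hydroxyl, or a weak intrinsic bias of the trans-fused cyclopentene, may deliver oxygen to the face anti to H-1. Fallback: from 25, N-bromosuccinimide in aqueous THF forms the bromonium ion on the face the peracid prefers, and water opens it anti at the tertiary C4 to give bromohydrin F10. K2CO3 in acetone then closes the epoxide on the opposite face, returning at 26.

## Further compounds

F1 | step 4 | (S)-4-isopropyl-1-(trimethylsilyloxy)cyclohex-1-ene | C[Si](C)(C)OC1=CC[C@@H](C(C)C)CC1
F2 | step 4 | (R)-4-isopropylcyclohex-2-en-1-one | O=C1C=C[C@@H](C(C)C)CC1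
F3 | step 4 | (3S,4R)-3-hydroxy-4-isopropylcyclohexan-1-one | O=C1C[C@H](O)[C@@H](C(C)C)CC1
F4 | step 4 | (3S,4R)-3-(tert-butyldimethylsilyloxy)-4-isopropylcyclohexan-1-one | O=C1C[C@H](O[Si](C)(C)C(C)(C)C)[C@@H](C(C)C)CC1
F5 | step 4 | (4R,5S)-5-(tert-butyldimethylsilyloxy)-4-isopropyl-1-(trimethylsilyloxy)cyclohex-1-ene | C[Si](C)(C)OC1=CC[C@H](C(C)C)[C@@H](O[Si](C)(C)C(C)(C)C)C1
F6 | step 4 | 3-(tert-butyldimethylsilyloxy)-4-isopropyl-1-(trimethylsilyloxy)bicyclo[4.1.0]heptane, mixture at the cyclopropane carbons | C[Si](C)(C)OC12CC1C[C@H](C(C)C)[C@@H](O[Si](C)(C)C(C)(C)C)C2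
F7 | step 4 | (5R,6S)-6-(tert-butyldimethylsilyloxy)-5-isopropylcyclohept-2-en-1-one | O=C1C=CC[C@H](C(C)C)[C@@H](O[Si](C)(C)C(C)(C)C)C1
F8 | step 4 | tert-butyldimethylsilyl ether of 13 | O=C1C[C@H](O[Si](C)(C)C(C)(C)C)[C@@H](C(C)C)C[C@H](C(C)=C)[C@H]1CC=C
F0 | step 12 | none | none
F9 | step 7 | spiro-epoxide of 13 at C10 (epoxide oxygen cis to the allyl group) | O[C@H]1C[C@@]2(CO2)[C@H](CC=C)[C@@H](C(C)=C)C[C@@H]1C(C)C
F10 | step 15 | 3-bromo-4,10-dihydroxyguaian-8-yl 3,4-dimethoxybenzoate (bromine anti to the C4 hydroxyl, C4 hydroxyl syn to H-1) | COc1ccc(C(=O)O[C@@H]2C[C@](C)(O)[C@@H]3C[C@H](Br)[C@@](C)(O)[C@H]3C[C@@H]2C(C)C)cc1OC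
A1 | alternative 1 | cyclohepta-1,4-diene with C8 methyl enol ether, C10 4-methoxybenzyl ether and C3 silyl ether | COC1=C[C@](C)(OCc3ccc(OC)cc3)[C@@H]2C[C@H](O[Si](C)(C)C(C)(C)C)[C@@H](C)C2=C[C@@H]1C(C)C
A2 | alternative 2 | bicyclo[5.3.0]deca-1(10),4-dien-3-one (guaiane numbering) with C8 silyl ether | CC1=C2C[C@H](C(C)C)[C@H](O[Si](C)(C)C(C)(C)C)CC(C)=C2CC1=O
A3 | alternative 3 | 7,10-oxa-bridged guai-5-ene with C8 triethylsilyl and C3 tert-butyldimethylsilyl ethers | CC[Si](CC)(CC)O[C@@H]1C[C@@]2(C)[C@@H]3C[C@H](O[Si](C)(C)C(C)(C)C)[C@@H](C)C3=C[C@]1(C(C)C)O2
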